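The benzylic C7–OH bond is traced back to a C7–Si bond, so that the whole stereochemical problem becomes one intramolecular hydrosilylation. The feature used is the 1,3-relationship of the hydroxyls on C7 (benzylic carbon on the 3,4,5-trimethoxyphenyl ring) and C9 (CH2OH) across C8, the carbon that carries the 4-allyl-2,6-dimethoxyphenoxy ring: a hydrosilane on O9 can add across a C7=C8 enol ether. In one operation this closes a 1,2-oxasilolane ring, forms C7–Si and C8–H on the same face and sets both stereocentres; oxidation of C–Si then gives the threo diol. The precursor is the (E)-2-aryloxy-3-arylallyl alcohol, fully assembled, as its O9 dimethylsilyl (Si–H) ether.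

Key step: step 6

Remark on numbering and configuration: C7 is the benzylic carbinol carbon, C8 the aryloxy-bearing carbon, C9 the CH2OH carbon. The target is 7R,8R, i.e. (1R,2R) as a propane-1,3-diol, threo. In 6, 7 and 9, E means that the trimethoxyphenyl group is trans to the aryloxy group and cis to C9. Syn addition to that alkene on the C7-Re/C8-Re face gives the 3,4-cis (3R,4R) silacycle 10, and oxidation with retention maps it onto 7R,8R.

Assumption: the sense of induction of the diphosphine on this substrate cannot be read from simpler cases. The route is written for the BINAP antipode that adds to the C7-Re/C8-Re face, to be identified in a first screen.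

Remark on the precursor: 9 keeps two methyl groups on silicon so that the tether stays small enough to reach a trisubstituted, aryloxy-flanked alkene. Its Si–O bond hydrolyses easily, so it is made salt-free and used without aqueous work-up or chromatography.

Step 1
Reactants: 1 ethyl 2-(diphenoxyphosphoryl)acetate
Product: 2 ethyl 2-diazo-2-(diphenoxyphosphoryl)acetate
Conditions: p-ABSA (1.1 equiv), DBU (1.1 equiv), MeCN, 0 °C to rt
Reagents that add atoms: 4-acetamidobenzenesulfonyl azide (p-ABSA), CC(=O)Nc1ccc(cc1)S(=O)(=O)N=[N+]=[N-]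
Why: Regitz diazo transfer: the CH2 between ester and phosphonate is deprotonated by DBU and attacks the sulfonyl azide, and the triazene collapses to the diazo compound and the sulfonamide; no stereocentre is formed.

Step 2
Reactants: 2 ethyl 2-diazo-2-(diphenoxyphosphoryl)acetate; 3 4-allyl-2,6-dimethoxyphenol
Product: 4 ethyl 2-(4-allyl-2,6-dimethoxyphenoxy)-2-(diphenoxyphosphoryl)acetate (racemic)
Conditions: Rh2(OAc)4 (1 mol %), PhMe, 80 °C, slow addition of 2 to 3 (1.2 equiv)
Reagents that add atoms: none
Why: Rh(II) carbenoid O–H insertion: the electrophilic acceptor/acceptor carbenoid should be captured by the phenol oxygen (oxonium ylide, then 1,2-proton shift) faster than it cyclopropanates the allyl alkene or the arene, which installs the hindered aryl ether without SN2 chemistry; the new centre is racemic and disappears in step 3.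

Step 3
Reactants: 4 ethyl 2-(4-allyl-2,6-dimethoxyphenoxy)-2-(diphenoxyphosphoryl)acetate; 5 3,4,5-trimethoxybenzaldehyde
Product: 6 ethyl (E)-2-(4-allyl-2,6-dimethoxyphenoxy)-3-(3,4,5-trimethoxyphenyl)prop-2-enoate (trimethoxyphenyl cis to the ester)
Conditions: NaH, THF, −78 °C; then 5, −78 to 0 °C
Reagents that add atoms: none
Why: Horner–Wadsworth–Emmons olefination in its diaryl phosphonate (cis-selective) variant: the electron-poor phosphorus makes collapse of the first-formed adduct fast, so the kinetic isomer with the aryl group cis to the ester (E by CIP, because OAr outranks CO2Et) should predominate and is purified by chromatography; no stereocentre.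

Step 4
Reactants: 6 ethyl (E)-2-(4-allyl-2,6-dimethoxyphenoxy)-3-(3,4,5-trimethoxyphenyl)prop-2-enoate
Product: 7 (E)-2-(4-allyl-2,6-dimethoxyphenoxy)-3-(3,4,5-trimethoxyphenyl)prop-2-en-1-ol
Conditions: DIBAL-H (2.5 equiv), CH2Cl2, −78 °C; Rochelle salt work-up
Reagents that add atoms: none
Why: DIBAL-H 1,2-reduction of an α,β-unsaturated ester to the allylic alcohol at low temperature, which should leave the enol ether geometry, the terminal alkene and the aryl ethers untouched; no stereocentre.

Step 5
Reactants: 7 (E)-2-(4-allyl-2,6-dimethoxyphenoxy)-3-(3,4,5-trimethoxyphenyl)prop-2-en-1-ol; 8 1,1,3,3-tetramethyldisilazane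
Product: 9 (E)-{[2-(4-allyl-2,6-dimethoxyphenoxy)-3-(3,4,5-trimethoxyphenyl)prop-2-en-1-yl]oxy}dimethylsilane
Conditions: (HMe2Si)2NH (1.5 equiv, neat), 50 °C; volatiles removed in vacuo, used crude
Reagents that add atoms: 1,1,3,3-tetramethyldisilazane (8), C[SiH](C)N[SiH](C)C
Why: O-silylation of a primary alcohol with a disilazane (transsilylation driven by loss of ammonia) gives the Si–H ether under neutral conditions with no salt to remove, so the labile product can be used directly.

Step 6
Reactants: 9 (E)-{[2-(4-allyl-2,6-dimethoxyphenoxy)-3-(3,4,5-trimethoxyphenyl)prop-2-en-1-yl]oxy}dimethylsilane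
Product: 10 (3R,4R)-4-(4-allyl-2,6-dimethoxyphenoxy)-2,2-dimethyl-3-(3,4,5-trimethoxyphenyl)-1,2-oxasilolane (3,4-cis)
Conditions: [Rh(BINAP)(acetone)2]BF4 (3 mol %, as whichever antipode delivers (3R,4R)-10; from [Rh(nbd)(BINAP)]BF4 and H2, H2 then removed), acetone, 0.02 M, 25 °C, Ar
Reagents that add atoms: none
Why: Proposed new method: the cationic Rh(I) diphosphine adds oxidatively to Si–H, the tethered C7=C8 enol ether coordinates, and migratory insertion followed by reductive elimination delivers Si to C7 and H to C8 on one face (syn), whether the silyl or the hydride migrates first. The closest known reaction types are the Rh(diphosphine)+-catalysed asymmetric cyclisation of 3-aryl allyl hydrosilyl ethers and the Pt-catalysed cyclisation of 2-alkoxy allyl hydrosilyl ethers, both followed by C–Si oxidation to 1,3-diols; a trisubstituted aryl enol ether has not been used in the asymmetric version. The 1,2-oxasilolane closes 5-endo-trig, because the O9–Si tether reaches C7 comfortably whereas bonding to C8 would require a four-membered ring. The relative configuration (3,4-cis) is fixed by syn addition to the E alkene, in which the trimethoxyphenyl group is cis to C9, and the absolute configuration (3R,4R, addition to the C7-Re/C8-Re face) is fixed by the BINAP antipode. The step needs enantiofacial selection, an unscrambled E geometry, reductive elimination faster than β-aryloxy or β-hydride elimination from the Rh alkyl, and preference for the tethered alkene over the remote allyl group; the C7 aryl group (the substituent associated with high selectivity in 3-aryl allyl silyl ethers), the short tether and high dilution are relied on for these.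

Step 7
Reactants: 10 (3R,4R)-4-(4-allyl-2,6-dimethoxyphenoxy)-2,2-dimethyl-3-(3,4,5-trimethoxyphenyl)-1,2-oxasilolane
Product: 11 (1R,2R)-2-(4-allyl-2,6-dimethoxyphenoxy)-1-(3,4,5-trimethoxyphenyl)propane-1,3-diol (7R,8R, threo; the target)
Conditions: 30% aq H2O2 (10 equiv), KF (2 equiv), KHCO3 (2 equiv), THF/MeOH 1:1, rt
Reagents that add atoms: hydrogen peroxide, OO
Why: Tamao–Fleming oxidation: hydroperoxide and fluoride attack the alkoxysilane to give a hypervalent silyl peroxide in which C7 migrates from Si to O with retention, and solvolysis of the Si–O bonds frees both hydroxyls; nucleophilic peroxide should not touch the terminal alkene or the arenes, and β-elimination of aryloxide is disfavoured because the ring holds the Si–C7 and C8–OAr bonds away from antiperiplanarity, in line with the known oxidation of 2-alkoxy-substituted oxasilolanes.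

Compound list
1 | ethyl 2-(diphenoxyphosphoryl)acetate | CCOC(=O)CP(=O)(Oc1ccccc1)Oc1ccccc1 | starting material
2 | ethyl 2-diazo-2-(diphenoxyphosphoryl)acetate | CCOC(=O)C(=[N+]=[N-])P(=O)(Oc1ccccc1)Oc1ccccc1 | intermediate
3 | 4-allyl-2,6-dimethoxyphenol | C=CCc1cc(OC)c(O)c(OC)c1 | starting material
4 | ethyl 2-(4-allyl-2,6-dimethoxyphenoxy)-2-(diphenoxyphosphoryl)acetate (racemic) | CCOC(=O)C(Oc1c(OC)cc(CC=C)cc1OC)P(=O)(Oc1ccccc1)Oc1ccccc1 | intermediate
5 | 3,4,5-trimethoxybenzaldehyde | COc1cc(C=O)cc(OC)c1OC | starting material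
6 | ethyl (E)-2-(4-allyl-2,6-dimethoxyphenoxy)-3-(3,4,5-trimethoxyphenyl)prop-2-enoate | C=CCc1cc(OC)c(O/C(C(=O)OCC)=C/c2cc(OC)c(OC)c(OC)c2)c(OC)c1 | intermediate
7 | (E)-2-(4-allyl-2,6-dimethoxyphenoxy)-3-(3,4,5-trimethoxyphenyl)prop-2-en-1-ol | C=CCc1cc(OC)c(O/C(CO)=C/c2cc(OC)c(OC)c(OC)c2)c(OC)c1 | intermediate
8 | 1,1,3,3-tetramethyldisilazane | C[SiH](C)N[SiH](C)C | starting material
9 | (E)-{[2-(4-allyl-2,6-dimethoxyphenoxy)-3-(3,4,5-trimethoxyphenyl)prop-2-en-1-yl]oxy}dimethylsilane | C=CCc1cc(OC)c(O/C(CO[SiH](C)C)=C/c2cc(OC)c(OC)c(OC)c2)c(OC)c1 | intermediate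
10 | (3R,4R)-4-(4-allyl-2,6-dimethoxyphenoxy)-2,2-dimethyl-3-(3,4,5-trimethoxyphenyl)-1,2-oxasilolane (3,4-cis) | C=CCc1cc(OC)c(O[C@@H]2CO[Si](C)(C)[C@@H]2c3cc(OC)c(OC)c(OC)c3)c(OC)c1 | intermediate
11 | (1R,2R)-2-(4-allyl-2,6-dimethoxyphenoxy)-1-(3,4,5-trimethoxyphenyl)propane-1,3-diol | C=CCc1cc(OC)c(O[C@H](CO)[C@H](O)c2cc(OC)c(OC)c(OC)c2)c(OC)c1 | target

Total step count: 7. Longest linear sequence: 7 steps (1 → 2 → 4 → 6 → 7 → 9 → 10 → 11); 3, 5 and 8 enter as purchased materials.

Steps most likely to fail

Step 6. The hindered trisubstituted aryl enol ether may fail to insert. The Rh alkyl may lose aryloxide or hydride instead of undergoing reductive elimination. The catalyst may isomerise or hydrosilylate the remote allyl group, or the facial selectivity may be poor. The fallback is an oxazolidinone-auxiliary boron aldol, known chemistry that sets out from 3 and comes back at 11. Phenol 3 is O-alkylated with bromoacetic acid (NaOH, H2O/THF, 60 °C) to 2-(4-allyl-2,6-dimethoxyphenoxy)acetic acid F1. F1 is activated with PivCl/Et3N in THF as 2-(4-allyl-2,6-dimethoxyphenoxy)acetic pivalic anhydride F2 (not isolated) and treated with LiCl and (S)-4-benzyloxazolidin-2-one to give (S)-3-[2-(4-allyl-2,6-dimethoxyphenoxy)acetyl]-4-benzyloxazolidin-2-one F3. Enolisation with Bu2BOTf/i-Pr2NEt (CH2Cl2, −78 °C) and addition of 5 should give the Evans syn aldol (S)-3-[(2S,3R)-2-(4-allyl-2,6-dimethoxyphenoxy)-3-hydroxy-3-(3,4,5-trimethoxyphenyl)propanoyl]-4-benzyloxazolidin-2-one F4. Syn here corresponds to threo, and the (S)-auxiliary to 7R,8R. LiBH4 (THF, 1 equiv H2O, 0 °C) then removes the auxiliary reductively and gives 11.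

Step 3. Kinetic control may be incomplete, so that the thermodynamic isomer with the trimethoxyphenyl group trans to the ester dominates; that isomer would lead to the erythro series. The fallback sets out from 4 (with 5) and comes back at 6. The olefination is accepted as it comes, and the unwanted ethyl (Z)-2-(4-allyl-2,6-dimethoxyphenoxy)-3-(3,4,5-trimethoxyphenyl)prop-2-enoate F5 is separated. F5 is then isomerised by visible-light triplet sensitisation (Ir(ppy)3 cat., MeCN, blue LED, rt). Energy transfer should excite the planar, more conjugated Z isomer preferentially and drain it into the twisted isomer 6, which is separated while F5 is recycled.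

Step 2. The carbenoid may be diverted into cyclopropanation of the allyl group, addition to the electron-rich arene or dimerisation, or a P–OPh bond may be lost on handling. The fallback avoids carbenoid and phosphonate chemistry, sets out from 3 and comes back at 6. Phenol 3 is alkylated with ethyl bromoacetate (K2CO3, acetone, reflux) to ethyl 2-(4-allyl-2,6-dimethoxyphenoxy)acetate F6. Its lithium enolate (LDA, THF, −78 °C) adds to 5 to give ethyl 2-(4-allyl-2,6-dimethoxyphenoxy)-3-hydroxy-3-(3,4,5-trimethoxyphenyl)propanoate F7 as a diastereomer mixture. Acetylation (Ac2O, Et3N, DMAP) gives ethyl 3-acetoxy-2-(4-allyl-2,6-dimethoxyphenoxy)-3-(3,4,5-trimethoxyphenyl)propanoate F8 (not isolated), and DBU-induced E1cB elimination should give mainly the thermodynamic ester F5. F5 is converted to 6 by the photosensitised isomerisation described for step 3.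

Further compounds
F1 | step 6 | 2-(4-allyl-2,6-dimethoxyphenoxy)acetic acid | C=CCc1cc(OC)c(OCC(=O)O)c(OC)c1
F2 | step 6 | 2-(4-allyl-2,6-dimethoxyphenoxy)acetic pivalic anhydride | C=CCc1cc(OC)c(OCC(=O)OC(=O)C(C)(C)C)c(OC)c1
F3 | step 6 | (S)-3-[2-(4-allyl-2,6-dimethoxyphenoxy)acetyl]-4-benzyloxazolidin-2-one | C=CCc1cc(OC)c(OCC(=O)N2[C@@H](Cc3ccccc3)COC2=O)c(OC)c1
F4 | step 6 | (S)-3-[(2S,3R)-2-(4-allyl-2,6-dimethoxyphenoxy)-3-hydroxy-3-(3,4,5-trimethoxyphenyl)propanoyl]-4-benzyloxazolidin-2-one | C=CCc1cc(OC)c(O[C@H](C(=O)N2[C@@H](Cc3ccccc3)COC2=O)[C@H](O)c4cc(OC)c(OC)c(OC)c4)c(OC)c1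
F5 | step 3 | ethyl (Z)-2-(4-allyl-2,6-dimethoxyphenoxy)-3-(3,4,5-trimethoxyphenyl)prop-2-enoate | C=CCc1cc(OC)c(O/C(C(=O)OCC)=C\c2cc(OC)c(OC)c(OC)c2)c(OC)c1
F6 | step 2 | ethyl 2-(4-allyl-2,6-dimethoxyphenoxy)acetate | C=CCc1cc(OC)c(OCC(=O)OCC)c(OC)c1
F7 | step 2 | ethyl 2-(4-allyl-2,6-dimethoxyphenoxy)-3-hydroxy-3-(3,4,5-trimethoxyphenyl)propanoate (racemic diastereomer mixture) | C=CCc1cc(OC)c(OC(C(=O)OCC)C(O)c2cc(OC)c(OC)c(OC)c2)c(OC)c1
F8 | step 2 | ethyl 3-acetoxy-2-(4-allyl-2,6-dimethoxyphenoxy)-3-(3,4,5-trimethoxyphenyl)propanoate (racemic diastereomer mixture) | C=CCc1cc(OC)c(OC(C(=O)OCC)C(OC(C)=O)c2cc(OC)c(OC)c(OC)c2)c(OC)c1
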